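The earlier runs and the new flask are calculated on assumed constants, and the scatter is random.

Between their last two readings, the odds of target over other capture product fall from 2.33 to 1.64 in maple at −10 °C, and from 1.88 to 1.27 in ash at 5 °C.

| flask | solid substrate | first nucleophile | second nucleophile | temperature | remark | time |
|---|---|---|---|---|---|---|
| maple | 0.016 M | 4 equiv | 2.5 equiv | −10 °C | run made earlier |  |
| ash | 0.016 M | 4 equiv | 1.7 equiv | 5 °C | run made earlier |  |
| cedar | 0.016 M | 4 equiv | 3.8 equiv | −10 °C | run made earlier |  |
| alder | 0.0080 M | 4 equiv | 2.5 equiv | 5 °C | run made earlier |  |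
| green | 0.016 M | 4.00 equiv (fed, over 25 h) | 2.50 equiv |  | the addition at −15 °C, then warmed to 5 °C; the feed brings no volume worth counting | 30 h |
| violet | 0.016 M | 4.00 equiv | 2.50 equiv | 5 °C | everything together at the start | 30 h |
| teal | 0.016 M | 4.00 equiv (fed, over 25 h) | 2.50 equiv | 5 °C | all else is in the flask from the start; the feed brings no volume worth counting | 30 h |
| blue | 0.016 M | 4.00 equiv | 2.50 equiv |  | everything together at the start at −15 °C, warmed to 5 °C at 25 h | 30 h |

- maple (time / h: target / %, other capture product / %, solid substrate / %): 5.00: 0, 0, 85; 10.0: 0, 1, 72; 15.0: 5, 1, 61; 30.0: 7, 3, 35; 60.0: 18, 11, 2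
- ash (time / h: target / %, other capture product / %, solid substrate / %): 8.00: 1, 0, 74; 15.0: 4, 4, 60; 20.0: 9, 5, 48; 30.0: 15, 8, 25; 40.0: 14, 11, 10
- cedar (time / h: target / %, other capture product / %, solid substrate / %): 6.00: 0, 0, 82; 10.0: 2, 4, 72; 20.0: 6, 3, 50; 40.0: 11, 12, 19; 96.0: 28, 30, 0
- alder (time / h: target / %, other capture product / %, solid substrate / %): 3.00: 1, 0, 85; 10.0: 0, 1, 44; 15.0: 9, 5, 18; 25.0: 12, 11, 0; 40.0: 12, 16, 2

(readings scatter by 1.5 percentage points)

* which flask leads in share of target in target plus other capture product ("all alike" within 1.5 percentage points) (green / violet / teal / blue / all alike)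
* share of target in target plus other capture product at the end, green
* share of target in target plus other capture product at the end, violet
* share of target in target plus other capture product at the end, teal
* share of target in target plus other capture product at the end, blue

- solid substrate is a solid; its amount is given per volume of the solution
- at the start none of the solid substrate is in solution

1. Bench rule: two nucleophiles compete, so the odds should follow their ratio. We define the capture ratio, a selectivity factor, as the odds divided by the ratio of charges: 1.02, read from the last maple reading. Maple has made 7% target and 3% other capture product by 30.0 h, against charges of 4 equiv and 2.5 equiv, so we let charges stand for [first nucleophile] and [second nucleophile].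

2. Cedar, on a different ratio, reads 0.871 at 40.0 h and 0.887 at 96.0 h.

3. The border: ash reads 0.797 at 30.0 h and 0.541 at 40.0 h, so as a reading 0.679 of it is left. Maple, read the same way from 30.0 h to 60.0 h, keeps 0.701, so in both runs a capture ratio read here belongs to its time of reading. Blue and green spend 0.167 of their run warm; violet and teal spend all of it at 5 °C.

4. Our reckoning: with charge ratio 1.60, blue gets 62.0%, and violet, on the ash value, 56.0%. A steady feed averages 0.5 of its charge while it runs, so green lies between 44.9% and blue. Teal, warm and fed, comes last.

5. The forecast names blue, with 53% for green, 51% for violet, 43% for teal and 59% for blue: “cold favours target, the feed opposes it”.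

6. The flasks give blue as leader: blue 61.7%, green 59.5%, violet 52.0%, teal 47.5%.

    starting material ⇌ intermediate (K = 0.0460, k = 0.0150 min⁻¹, Ea = 94.0 kJ mol⁻¹, ΔH = −18.0 kJ mol⁻¹)
    first nucleophile + intermediate → target (k = 0.220 M⁻¹ min⁻¹, Ea = 69.0 kJ mol⁻¹)
    second nucleophile + intermediate → other capture product (k = 0.150 M⁻¹ min⁻¹, Ea = 58.0 kJ mol⁻¹)
    target → over-reaction product (k = 0.00130 min⁻¹, Ea = 92.0 kJ mol⁻¹)
    solid substrate ⇌ starting material, rate k5*(cs5 - [starting material]) while solid is left; crystals form when [starting material] > cs5 (solubility = 15.0 mM, k = 5.80 × 10⁻⁴ min⁻¹)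
    first nucleophile → decomposition product (k = 1.10 × 10⁻⁶ min⁻¹, Ea = 112 kJ mol⁻¹)
    (constants at 5 °C)

In blue, dissolution of the solid had done half of its turnover by 12.0 h, while the passing of starting material into intermediate took until 25.9 h, so capture ran late. At 30.0 h blue holds 9.26% target, 5.74% other capture product and 2.66% over-reaction product, with 97% and 98% of the nucleophile charges left, which gives a capture ratio of 1.01. For the neighbour of blue on 1.60 equiv of first nucleophile, 1.02 gives 39.6%; that flask gives 39.2%.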